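## Analysis of the target

Hispidulin 7-sulfate is a flavone: a benzo ring A fused to a 4-pyranone ring C, which carries a 4-hydroxyphenyl ring B at C2. It has no stereocentre, so the whole problem is one of constitution. Ring A bears three contiguous oxygens, 5-OH (hydrogen-bonded to the C4 carbonyl), 6-OMe and the 7-O-sulfate, and a single C–H at C8. This 5,6,7-pattern has to be secured against the isomeric 5,7,8-pattern, which ambiguous ring closures or opening and reclosure of ring C can deliver instead. The aryl sulfate monoester is the most delicate group: it is very polar, tolerates base but not acid or Lewis acid, and therefore has to be installed last. The pyranone is electrophilic towards strong nucleophiles, and the 6-methyl ether, squeezed between two oxygens, is the ether most exposed to Lewis-acid dealkylation. Of the three phenolic oxygens only O7 may be sulfated, so the protecting groups must free 7-OH (and the unreactive, chelated 5-OH) while O4' stays masked. The plan rests on the C2–C1' bond between ring C and ring B: C2–H is the only enone β C–H of a chromone, so ring B can be attached last by C–H arylation to a chromone whose ring A oxygenation is already fixed.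

## Retrosynthetic reasoning

**12 to 10.** The S–O bond at O7 is cut first, together with the acetyl group on O4'. Sulfation must be the last bond-forming event because no acidic or Lewis-acidic step may follow it. In 10 the 5-OH is locked in its hydrogen bond to the C4 carbonyl and O4' is an ester, so a sulfating agent can only reach 7-OH. The ester (in 11, not isolated) is then removed by mild base, towards which an aryl sulfate anion is inert.

**10 to 9.** The two O–alkyl bonds at O5 and O7 are cut. Isopropyl ethers are chosen for these positions because benzyl-type ethers would fail twice on the way to the chromone: their phenyl rings offer unhindered C–H bonds to the iridium-catalysed borylation, and they are labile under Lewis-acid acylation. Isopropyl ethers have no aromatic C–H, resist the acylation and the aerobic palladium coupling, and are still cleaved by a boron trihalide under conditions that spare a methyl ether and an aryl ester. The forward step must dealkylate O5 and O7 without touching the 6-OMe or the acetate.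

**9 to 7 and 8.** The C2–C1' bond is cut; this is the strategic disconnection. C2 of 7 carries the only enone β-hydrogen, so the chromone needs no prefunctionalisation, the route becomes convergent, and ring B stays exchangeable at the last C–C bond formation. Forward, the aryl group of 8 must be delivered to C2 and not C3, and the enone must be regenerated oxidatively rather than left as the saturated ketone.

**7 to 5.** Ring C is opened at O1–C2 and the C2–C3 bond is cut, which removes C2 as a one-carbon unit and leads back to ortho-hydroxyacetophenone 5 through enaminone 6. Forward, a formamide acetal condenses at the acetyl methyl group, and acid then makes the phenol oxygen add to the enaminone β-carbon with loss of the amine. The ethers must survive brief acid.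

**5 to 4.** The aryl–acyl bond (C4a–C4) is cut. Phenol 4 is mirror-symmetric: its only two ring C–H positions, both ortho to the hydroxyl group, are equivalent, so acylation can give only one ketone. In that ketone the oxygen that becomes O1 is the free phenol, and the oxygens that become O5 and O7 are ethers. The 5,6,7-pattern is therefore fixed here by symmetry, before ring C or ring B exists.

**4 to 2.** The C–O bond para to the methoxy group is cut. The only ring C–H of 2 without an ortho neighbour is C5, exactly the position that must carry the oxygen, so a sterically governed C–H borylation (boronate 3) followed by oxidation is the direct way in.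

**2 to 1.** The two O–isopropyl bonds are cut. Diol 1 is commercial and already has the methoxy group flanked by the two oxygens that become O5 and O7.

## Alternatives that were turned down

Alternative 1: Ring A is built last instead of ring B being attached last. The disconnection cuts C7–C8 and C5–C6 and takes 4'-O-benzylhispidulin A1 back to methyl 6-[4-(benzyloxy)phenyl]-2-methyl-4-oxo-4H-pyran-3-carboxylate A2 and methyl methoxyacetate A3.

- Forward key step: LiN(iPr)2 forms the extended enolate at the 2-methyl group of A2, Claisen acylation by A3 makes the side-chain ketone, and a second enolisation at the methoxy-bearing carbon drives a Dieckmann closure onto the ring ester; tautomerisation then aromatises ring A and gives A1.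
- For it: the methoxy group comes in with A3 and can only end up at C6. A1 emerges with free 5-OH and 7-OH, so ring A needs no protecting groups. On protecting-group economy it is stronger than the chosen route.
- Against it: the second enolisation must occur at the less acidic carbon of a dicarbonyl chain, so a dianion is needed. The pyranone of A2 is itself an electrophile for the same base and for the methoxide released. The nucleophile is an α-alkoxy enolate attacking a hindered, vinylogous ester. A2 also needs several steps of its own.
- Comparison: two C–C bonds and an aromatisation in one operation on a sensitive pyranone concentrate more risk than the single, precedented bond formation of the chosen route. In place of the protecting-group economy, the chosen route offers intermediates 4, 5 and 7 by routine reactions and a ring B that can be varied at the coupling.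

Alternative 2: The C5–O bond is made last. The disconnection removes the 5-hydroxyl of 4'-O-acetylhispidulin 7-(2,2,2-trichloroethyl sulfate) A4 and leads to its 5-unsubstituted congener, 4'-acetoxy-6-methoxyflavon-7-yl 2,2,2-trichloroethyl sulfate A5. The oxygen is delivered by the oxidant [bis(trifluoroacetoxy)iodo]benzene A6.

- Forward key step: the C4 carbonyl of A5 binds [RuCl2(p-cymene)]2 (divalent ruthenium), cyclometalation at the peri C5–H gives a five-membered ruthenacycle, and A6 in trifluoroacetic acid and its anhydride turns it into the C5–O bond of A4.
- For it: ring A then needs only two oxygens from the start, 7-OH is the only free phenol early on so the sulfate can travel in protected form as far as A4, and carbonyl direction inherently prefers C5 over C8. On step count it is at least equal.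
- Against it: C5 in A5 lies between the peri carbonyl and the 6-methoxy group, so the metallacycle must form at a doubly flanked position. The electron-rich 6,7-dioxygenated ring sits with A6 in a strongly oxidising, acidic medium that invites oxidative demethylation or attack at C8. The acetate and the sulfate diester of A4 must survive the acid and anhydride. All of this happens on the most advanced intermediate.
- Comparison: the chosen route has every ring A oxygen in place, by symmetry, before any metal-catalysed C–H step, and its key step runs in a neutral medium on the cheap chromone 7, so a failure costs less.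

Alternative 3: The C6–OMe bond is made on a preformed flavone. The disconnection cuts C6–O of 4'-O-benzyl-7-O-(methoxymethyl)hispidulin A7 and leads to 4'-O-benzyl-6-iodo-7-O-(methoxymethyl)apigenin A8 and sodium methoxide A9.

- Forward key step: Ullmann-type substitution of the iodide of A8 by A9 under CuBr (monovalent copper) in DMF–methanol gives A7.
- For it: A8 derives in a few steps from a cheap commercial flavone that lacks only the 6-oxygen, with iodination directed ortho to the chelated 5-OH. This is probably the shortest route, and on step count and cost of starting material it is stronger than the chosen one.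
- Against it: the constitution depends on 6- versus 8-iodination and on the absence of base-induced opening and reclosure of ring C (Wessely–Moser-type scrambling) under hot A9, which would give the 8-methoxy isomer, hard to tell apart from A7. Hydrodeiodination of A8 competes. An acidic removal of the methoxymethyl group from A7 must still precede sulfation.
- Comparison: in place of brevity, the chosen route offers a ring A pattern guaranteed by the symmetry of 4 rather than by a selectivity, and a late, modular introduction of ring B.

Key step: step 5

## Route

Assumption: the target is taken as the free hydrogen sulfate as drawn; it would be released from its potassium salt by proton exchange just before isolation, the salt being the storable form. Compounds 1 and 8 are taken as commercial.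

Step 1
Reactants: 1 2-methoxyresorcinol (2-methoxybenzene-1,3-diol)
Product: 2 1,3-diisopropoxy-2-methoxybenzene
Conditions: 2-bromopropane (4 equiv), K2CO3 (4 equiv), KI (0.1 equiv), DMF, 70 °C
Reagents that add atoms: 2-bromopropane, CC(C)Br
Why: Williamson etherification of both phenols, with excess secondary bromide to offset E2 loss; isopropyl ethers carry no aromatic C–H to compete in step 2 and resist the Lewis acid of step 3.

Step 2
Reactants: 2 1,3-diisopropoxy-2-methoxybenzene
Product: 4 3,5-diisopropoxy-4-methoxyphenol, via aryl pinacol boronate 3 (not isolated)
Conditions: B2pin2 (1.0 equiv), [Ir(OMe)(cod)]2 (1.5 mol%), 4,4'-di-tert-butyl-2,2'-bipyridine (3 mol%), THF, 80 °C (sealed tube); then aq. NaOH, 30% H2O2, 0 °C to rt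
Reagents that add atoms: bis(pinacolato)diboron, CC1(C)OB(OC1(C)C)B1OC(C)(C)C(C)(C)O1; hydrogen peroxide, OO
Why: Iridium-catalysed arene C–H borylation is sterically governed, and C5–H is the only ring C–H of 2 without an ortho substituent; basic peroxide then oxidises the C–B bond to the phenol, which should be handled under inert gas because it is electron-rich.

Step 3
Reactants: 4 3,5-diisopropoxy-4-methoxyphenol
Product: 5 1-(2-hydroxy-4,6-diisopropoxy-5-methoxyphenyl)ethanone
Conditions: AcOH, BF3·OEt2 (3 equiv), 65 °C; then aq. NaOAc, MeOH, 60 °C
Reagents that add atoms: acetic acid, CC(=O)O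
Why: Friedel–Crafts ortho-acylation (Fries-type manifold) at one of the two equivalent positions of the symmetric phenol, so only one ketone can form; the product is held as its difluoroboron chelate through the phenol oxygen, which keeps the carbonyl from assisting cleavage of the neighbouring isopropyl ether.

Step 4
Reactants: 5 1-(2-hydroxy-4,6-diisopropoxy-5-methoxyphenyl)ethanone
Product: 7 5,7-diisopropoxy-6-methoxy-4H-chromen-4-one, via enaminone 6 (not isolated)
Conditions: Me2NCH(OMe)2 (3 equiv), toluene, 100 °C; evaporate; then conc. HCl, CH2Cl2, rt
Reagents that add atoms: N,N-dimethylformamide dimethyl acetal, COC(OC)N(C)C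
Why: Condensation of the methyl ketone with the amide acetal gives the E-configured β-dimethylaminoenone; acid then triggers 6-endo addition of the phenol oxygen to the enaminone β-carbon and loss of dimethylamine, the standard enaminone route to 2,3-unsubstituted chromones.

Step 5
Reactants: 7 5,7-diisopropoxy-6-methoxy-4H-chromen-4-one; 8 4-acetoxyphenylboronic acid
Product: 9 4-(5,7-diisopropoxy-6-methoxy-4-oxo-4H-chromen-2-yl)phenyl acetate (4'-O-acetyl-5,7-di-O-isopropylhispidulin)
Conditions: 8 (3 equiv, in portions), Pd(OCOCF3)2 (10 mol%), O2 (1 atm), DMSO, 80 °C
Reagents that add atoms: none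
Why: Transmetalation from boron gives an aryl palladium trifluoroacetate (divalent palladium), which adds syn across C2=C3 with the aryl group on the electrophilic β-carbon C2 and palladium on C3. The C3 palladium enolate can move to the other face through its oxygen-bound form and then lose the C2 hydrogen by β-hydride elimination, forming the C2–C1' bond and restoring the pyranone; zerovalent palladium is reoxidised by O2. If the enolate is protonated instead, the saturated ketone is dehydrogenated by the same Pd(OCOCF3)2/DMSO/O2 system, so both paths should lead to 9. The closest known reaction type is the oxidative Heck-type C2 arylation of chromones with arylboronic acids. No ring is closed and no stereocentre is formed. The selectivity needed is C2 over C3, secured by the polarity of the vinylogous ester and by C2 being the only enone β C–H of 7. The medium is free of base and nucleophile, which the aryl acetate and the isopropyl ethers should tolerate, and the excess of 8 allows for homocoupling and protodeboronation.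

Step 6
Reactants: 9 4-(5,7-diisopropoxy-6-methoxy-4-oxo-4H-chromen-2-yl)phenyl acetate
Product: 10 4-(5,7-dihydroxy-6-methoxy-4-oxo-4H-chromen-2-yl)phenyl acetate (hispidulin 4'-acetate)
Conditions: BCl3 (1 M in CH2Cl2, 5 equiv), CH2Cl2, −78 °C to 0 °C; then ice-water
Reagents that add atoms: none
Why: Lewis-acid dealkylation: the 5-ether is cleaved first with chelation to the C4 carbonyl, and the 7-ether follows by ionisation of the secondary alkyl–oxygen bond, far faster than SN2 demethylation at 6-OMe; the aryl acetate has no ionisable alkyl–oxygen bond and should persist at or below 0 °C.

Step 7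
Reactants: 10 4-(5,7-dihydroxy-6-methoxy-4-oxo-4H-chromen-2-yl)phenyl acetate
Product: 12 hispidulin 7-sulfate, via 4'-O-acetylhispidulin 7-sulfate 11 (not isolated)
Conditions: SO3·pyridine (3 equiv), pyridine, 25–40 °C; evaporate; then K2CO3, MeOH, rt; then H+ form cation-exchange resin, 0 °C, freeze-dry
Reagents that add atoms: sulfur trioxide–pyridine complex, O=S(=O)([O-])[n+]1ccccc1
Why: O-sulfonation of the only reactive phenol: 7-OH is acidic and unchelated, 5-OH is locked in its hydrogen bond to the C4 carbonyl and O4' is acetylated; carbonate methanolysis then removes the aryl acetate while the sulfate monoester anion is inert to base, and cold proton exchange gives the acid form drawn.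

## Compound list

1 | 2-methoxyresorcinol (2-methoxybenzene-1,3-diol) | COc1c(O)cccc1O | starting material
2 | 1,3-diisopropoxy-2-methoxybenzene | COc1c(OC(C)C)cccc1OC(C)C | intermediate
3 | 2-(3,5-diisopropoxy-4-methoxyphenyl)-4,4,5,5-tetramethyl-1,3,2-dioxaborolane | COc1c(OC(C)C)cc(B2OC(C)(C)C(C)(C)O2)cc1OC(C)C | intermediate
4 | 3,5-diisopropoxy-4-methoxyphenol | COc1c(OC(C)C)cc(O)cc1OC(C)C | intermediate
5 | 1-(2-hydroxy-4,6-diisopropoxy-5-methoxyphenyl)ethanone | CC(=O)c1c(O)cc(OC(C)C)c(OC)c1OC(C)C | intermediate
6 | (E)-3-(dimethylamino)-1-(2-hydroxy-4,6-diisopropoxy-5-methoxyphenyl)prop-2-en-1-one | CN(C)/C=C/C(=O)c1c(O)cc(OC(C)C)c(OC)c1OC(C)C | intermediate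
7 | 5,7-diisopropoxy-6-methoxy-4H-chromen-4-one | COc1c(OC(C)C)cc2occc(=O)c2c1OC(C)C | intermediate
8 | 4-acetoxyphenylboronic acid | CC(=O)Oc1ccc(B(O)O)cc1 | starting material
9 | 4-(5,7-diisopropoxy-6-methoxy-4-oxo-4H-chromen-2-yl)phenyl acetate | COc1c(OC(C)C)cc2oc(-c3ccc(OC(C)=O)cc3)cc(=O)c2c1OC(C)C | intermediate
10 | 4-(5,7-dihydroxy-6-methoxy-4-oxo-4H-chromen-2-yl)phenyl acetate | COc1c(O)cc2oc(-c3ccc(OC(C)=O)cc3)cc(=O)c2c1O | intermediate
11 | 4-[5-hydroxy-6-methoxy-4-oxo-7-(sulfooxy)-4H-chromen-2-yl]phenyl acetate | COc1c(OS(=O)(=O)O)cc2oc(-c3ccc(OC(C)=O)cc3)cc(=O)c2c1O | intermediate
12 | hispidulin 7-sulfate | COc1c(OS(=O)(=O)O)cc2oc(-c3ccc(O)cc3)cc(=O)c2c1O | target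

## Step count and least certain steps

Total step count: 7. Longest linear sequence: 7 steps (1 to 12; 8 is purchased).

**Step 5 (key step).** Protonolysis of the C3 palladium enolate may outrun β-hydride elimination and leave the reaction at the saturated ketone if the in-situ dehydrogenation is slow. Oxidative homocoupling and protodeboronation may consume the boron reagent, and the electron-rich vinylogous ester may insert slowly enough for the catalyst to aggregate. Fallback, setting out from 7: deprotonative zincation at C2 with TMPZnCl·LiCl (THF, 25 °C, no added Lewis acid) should give (5,7-diisopropoxy-6-methoxy-4-oxo-4H-chromen-2-yl)zinc chloride F1. Negishi coupling of F1 with 4-iodophenyl acetate F2 under Pd(dba)2 and tri(2-furyl)phosphine (zerovalent palladium) returns to the route at 9. The organozinc reagent tolerates the ester, and the bond is made by metalation and cross-coupling instead of oxidative insertion.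

**Step 3.** Lewis-acid dealkylation of the isopropyl ether next to the new carbonyl, or oxidative degradation of the electron-rich phenol at elevated temperature, could erode the acylation. Fallback, setting out from 4: protection with chloromethyl methyl ether and iPr2NEt gives 1,3-diisopropoxy-2-methoxy-5-(methoxymethoxy)benzene F3. Directed ortho-lithiation (n-BuLi, THF, 0 °C) at one of its two equivalent ring positions and quenching with N-methoxy-N-methylacetamide gives 1-[4,6-diisopropoxy-5-methoxy-2-(methoxymethoxy)phenyl]ethanone F4. HCl in methanol removes the acetal and returns to the route at 5, with no Lewis acid involved.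

**Step 6.** If the 7-ether needs warming, acyl cleavage of the 4'-acetate or demethylation at the crowded 6-OMe could set in before dealkylation is complete. Fallback, setting out from 7: BCl3 is applied at the chromone stage, where no ester is present, to give 5,7-dihydroxy-6-methoxy-4H-chromen-4-one F5. Benzyl bromide and K2CO3 in DMF at 70 °C give 5,7-bis(benzyloxy)-6-methoxy-4H-chromen-4-one F6, which has no further borylation or acylation to face. Coupling of F6 with 8 as in step 5 gives 4-[5,7-bis(benzyloxy)-6-methoxy-4-oxo-4H-chromen-2-yl]phenyl acetate F7. Neutral hydrogenolysis (H2, Pd/C, ethyl acetate–THF) returns to the route at 10.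

**Step 7.** Over-sulfation or incomplete conversion, solvolytic loss of the sulfate during proton exchange, and the difficulty of purifying a very polar salt are the likely problems. Fallback, setting out from 10: 2,2,2-trichloroethyl chlorosulfate with Et3N and 4-(dimethylamino)pyridine in THF should give the neutral sulfate diester 4-{5-hydroxy-6-methoxy-4-oxo-7-[(2,2,2-trichloroethoxy)sulfonyloxy]-4H-chromen-2-yl}phenyl acetate F8, which can be purified on silica. Reductive unmasking (Zn, HCO2NH4, methanol) returns to the route at 11, formed as its ammonium salt, after which the methanolysis and proton exchange of step 7 lead on to 12.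

## Further compounds

F1 | step 5 | (5,7-diisopropoxy-6-methoxy-4-oxo-4H-chromen-2-yl)zinc chloride | COc1c(OC(C)C)cc2oc([Zn]Cl)cc(=O)c2c1OC(C)C
F2 | step 5 | 4-iodophenyl acetate | CC(=O)Oc1ccc(I)cc1
F3 | step 3 | 1,3-diisopropoxy-2-methoxy-5-(methoxymethoxy)benzene | COCOc1cc(OC(C)C)c(OC)c(OC(C)C)c1
F4 | step 3 | 1-[4,6-diisopropoxy-5-methoxy-2-(methoxymethoxy)phenyl]ethanone | COCOc1cc(OC(C)C)c(OC)c(OC(C)C)c1C(C)=O
F5 | step 6 | 5,7-dihydroxy-6-methoxy-4H-chromen-4-one | COc1c(O)cc2occc(=O)c2c1O
F6 | step 6 | 5,7-bis(benzyloxy)-6-methoxy-4H-chromen-4-one | COc1c(OCc2ccccc2)cc2occc(=O)c2c1OCc1ccccc1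
F7 | step 6 | 4-[5,7-bis(benzyloxy)-6-methoxy-4-oxo-4H-chromen-2-yl]phenyl acetate | COc1c(OCc2ccccc2)cc2oc(-c3ccc(OC(C)=O)cc3)cc(=O)c2c1OCc1ccccc1
F8 | step 7 | 4-{5-hydroxy-6-methoxy-4-oxo-7-[(2,2,2-trichloroethoxy)sulfonyloxy]-4H-chromen-2-yl}phenyl acetate | COc1c(OS(=O)(=O)OCC(Cl)(Cl)Cl)cc2oc(-c3ccc(OC(C)=O)cc3)cc(=O)c2c1O
A1 | alternative 1 | 4'-O-benzylhispidulin | COc1c(O)cc2oc(-c3ccc(OCc4ccccc4)cc3)cc(=O)c2c1O
A2 | alternative 1 | methyl 6-[4-(benzyloxy)phenyl]-2-methyl-4-oxo-4H-pyran-3-carboxylate | COC(=O)c1c(C)oc(-c2ccc(OCc3ccccc3)cc2)cc1=O
A3 | alternative 1 | methyl methoxyacetate | COCC(=O)OC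
A4 | alternative 2 | 4'-O-acetylhispidulin 7-(2,2,2-trichloroethyl sulfate) | COc1c(O)c2c(=O)cc(-c3ccc(OC(C)=O)cc3)oc2cc1OS(=O)(=O)OCC(Cl)(Cl)Cl
A5 | alternative 2 | 4'-acetoxy-6-methoxyflavon-7-yl 2,2,2-trichloroethyl sulfate | COc1cc2c(=O)cc(-c3ccc(OC(C)=O)cc3)oc2cc1OS(=O)(=O)OCC(Cl)(Cl)Cl
A6 | alternative 2 | [bis(trifluoroacetoxy)iodo]benzene | O=C(OI(OC(=O)C(F)(F)F)c1ccccc1)C(F)(F)F
A7 | alternative 3 | 4'-O-benzyl-7-O-(methoxymethyl)hispidulin | COCOc1cc2oc(-c3ccc(OCc4ccccc4)cc3)cc(=O)c2c(O)c1OC
A8 | alternative 3 | 4'-O-benzyl-6-iodo-7-O-(methoxymethyl)apigenin | COCOc1cc2oc(-c3ccc(OCc4ccccc4)cc3)cc(=O)c2c(O)c1I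
A9 | alternative 3 | sodium methoxide | C[O-].[Na+]
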